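The target is a C8–C8'' biflavone. C8'' of the apigenin unit (unit 2) sits in ring A'' between the oxygen-bearing carbons C7'' and C8a'', with C5''–O para, so ring A'' is a 2-substituted phloroglucinol. That ring is therefore grown, not coupled. Its six carbons are a hexanoate chain whose C6 is a CH2 already bonded to C8 of the acacetin unit (unit 1), placed there by a 7-O-allyl Claisen shift. One base-induced intramolecular Claisen condensation (C6 onto C1) closes ring A'' and aromatises it. The precursor is a 6-(flavon-8-yl)-3,5-dioxohexanoate carried as its C3 benzyl enol ether. It is released in the flask from the 4-benzyloxypyran-2-one.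

Key step: step 9

Assumption: the target SMILES carries no descriptor for the C8–C8'' axis, so the racemic atropisomer mixture is taken as the target; the axis becomes stereogenic only in step 11.

Remarks on the design
- **Chain numbering and ring map.** C1 is the ester carbonyl and C6 is the CH2 on flavone C8. C6 becomes C8''. C1 and C5 become C7'' and C8a''. C3 becomes C5''. C2 and C4 become C6'' and C4a''.
- **Why the free dioxo ester 13 is not cyclised directly.** Alkoxide deprotonates 13 first at C4 and C2, which turns the ester into an unreactive enolate. Its O-cyclised product 14 is a vinylogous acid whose anion resists alkoxide, so it would drain material irreversibly.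
- **The fix.** Compound 13 is taken through 14 on purpose and capped at O4 with benzyl. The neutral lactone 16 can be reopened by alkoxide, and its open form 17 has no acidic C2–H.
- **A second use for the same benzyl group.** It ends on the para oxygen (5''-O), where it forces the second pyranone to close through a flanking oxygen. No selective benzylation of a C-alkylation-prone triol is then needed.
- **The 5-O-benzyl group of unit 1** stays on until the last step. A transient opening of that pyranone can then only reclose the same way.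

Step 1
Reactants: 1 acacetin; 2 allyl bromide; 3 benzyl bromide
Product: 5 7-(allyloxy)-5-(benzyloxy)-2-(4-methoxyphenyl)chromen-4-one, via 7-O-allylacacetin 4 (not isolated)
Conditions: K2CO3, DMF, 2 (1.05 equiv), rt; then 3 (1.5 equiv), 80 °C
Reagents that add atoms: allyl bromide C=CCBr; benzyl bromide BrCc1ccccc1
Why: Two-stage Williamson etherification, in which the free and more acidic 7-OH is allylated at room temperature, while the 5-OH, hydrogen-bonded to the C4 carbonyl, reacts only on heating with the second halide.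

Step 2
Reactants: 5 7-(allyloxy)-5-(benzyloxy)-2-(4-methoxyphenyl)chromen-4-one
Product: 6 8-allyl-5-(benzyloxy)-7-hydroxy-2-(4-methoxyphenyl)chromen-4-one
Conditions: PhNEt2, 200–210 °C, Ar
Reagents that add atoms: none
Why: Aromatic Claisen rearrangement ([3,3] shift, then tautomerisation), which with the 5-oxygen alkylated should end at C8, the terminus favoured in 7-allyloxychromones by C7–C8 bond fixation and less crowded than C6 next to the benzyloxy group.

Step 3
Reactants: 6 8-allyl-5-(benzyloxy)-7-hydroxy-2-(4-methoxyphenyl)chromen-4-one; 3 benzyl bromide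
Product: 7 8-allyl-5,7-bis(benzyloxy)-2-(4-methoxyphenyl)chromen-4-one
Conditions: BnBr, K2CO3, DMF, 60 °C
Reagents that add atoms: benzyl bromide BrCc1ccccc1
Why: Williamson etherification of the only free phenol, needed because a free 7-OH would later close onto the C8 side chain as a lactol or benzofuranone.

Step 4
Reactants: 7 8-allyl-5,7-bis(benzyloxy)-2-(4-methoxyphenyl)chromen-4-one
Product: 8 [5,7-bis(benzyloxy)-2-(4-methoxyphenyl)-4-oxochromen-8-yl]acetaldehyde
Conditions: OsO4 (cat.), NaIO4, 2,6-lutidine, dioxane/H2O, rt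
Reagents that add atoms: osmium tetroxide O=[Os](=O)(=O)=O (catalytic oxygen carrier); sodium periodate [Na+].[O-]I(=O)(=O)=O
Why: Lemieux–Johnson cleavage, selective for the terminal alkene because the flavone C2=C3 bond is a conjugated, electron-poor vinylogous ester; this is the reaction type used to make flavone-8-acetic acids from 8-allylflavones.

Step 5
Reactants: 8 [5,7-bis(benzyloxy)-2-(4-methoxyphenyl)-4-oxochromen-8-yl]acetaldehyde
Product: 9 [5,7-bis(benzyloxy)-2-(4-methoxyphenyl)-4-oxochromen-8-yl]acetic acid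
Conditions: NaClO2, NaH2PO4, 2-methyl-2-butene, t-BuOH/THF/H2O, rt
Reagents that add atoms: sodium chlorite [Na+].[O-]Cl=O
Why: Pinnick oxidation, mild enough for benzyl ethers and the flavone, with the alkene scavenger keeping hypochlorous acid away from the electron-rich rings.

Step 6
Reactants: 9 [5,7-bis(benzyloxy)-2-(4-methoxyphenyl)-4-oxochromen-8-yl]acetic acid; 10 methyl acetoacetate
Product: 13 methyl 6-[5,7-bis(benzyloxy)-2-(4-methoxyphenyl)-4-oxochromen-8-yl]-3,5-dioxohexanoate, via acyl imidazolide 11 (not isolated), via dilithio acetoacetate dianion 12 (not isolated)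
Conditions: 9, CDI, THF, rt; added at −78 °C to 12 [10 (3 equiv), LiN(iPr)2 (6 equiv), THF, −78 to 0 °C]; 1 M HCl
Reagents that add atoms: methyl acetoacetate COC(=O)CC(C)=O
Why: γ-Acylation of a Weiler-type β-keto ester dianion by an N-acylimidazole, a standard entry to 3,5-dioxo esters, where the excess dianion absorbs the acidic protons of imidazole and of the product and the low temperature spares the deactivated 5,7-dialkoxyflavone.

Step 7
Reactants: 13 methyl 6-[5,7-bis(benzyloxy)-2-(4-methoxyphenyl)-4-oxochromen-8-yl]-3,5-dioxohexanoate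
Product: 14 5,7-bis(benzyloxy)-8-[(4-hydroxy-2-oxopyran-6-yl)methyl]-2-(4-methoxyphenyl)chromen-4-one
Conditions: DBU, toluene, 80–110 °C; 1 M HCl
Reagents that add atoms: none
Why: Base-induced lactonisation of a 3,5-dioxo ester through the C5 enol oxygen, the normal and well-documented fate of such esters with amidine bases.

Step 8
Reactants: 14 5,7-bis(benzyloxy)-8-[(4-hydroxy-2-oxopyran-6-yl)methyl]-2-(4-methoxyphenyl)chromen-4-one; 15 benzyl alcohol
Product: 16 5,7-bis(benzyloxy)-8-{[4-(benzyloxy)-2-oxopyran-6-yl]methyl}-2-(4-methoxyphenyl)chromen-4-one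
Conditions: BnOH, PPh3, DIAD, THF, 0 °C to rt
Reagents that add atoms: benzyl alcohol OCc1ccccc1
Why: Mitsunobu etherification, for which the acidic 4-hydroxypyran-2-one is an ideal pronucleophile and which is known to alkylate at O4, avoiding the C3-benzylation seen with benzyl halides and base.

Step 9
Reactants: 16 5,7-bis(benzyloxy)-8-{[4-(benzyloxy)-2-oxopyran-6-yl]methyl}-2-(4-methoxyphenyl)chromen-4-one; 15 benzyl alcohol (as NaOBn)
Product: 18 5,7-bis(benzyloxy)-8-[4-(benzyloxy)-2,6-dihydroxyphenyl]-2-(4-methoxyphenyl)chromen-4-one, via open-chain benzyl ester 17 (not isolated)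
Conditions: NaH (4 equiv), BnOH (1.5 equiv), THF (0.02 M), 0 °C to reflux; then 1 M HCl
Reagents that add atoms: none
Why: Proposed new method: benzyloxide adds to the lactone carbonyl of 16 and opens it to the extended enolate of 17, in which C1 and C4 stay cis across C2=C3; proton transfer or a second deprotonation by NaH then places charge on the benzylic C6, acidified by the C5 ketone and the aryl group, and C6 attacks the ester carbonyl C1 with loss of benzyloxide. The 2-aryl-5-benzyloxycyclohex-4-ene-1,3-dione so formed tautomerises to the resorcinol and is held as its bis-phenoxide, so the net change is an isomerisation of the pyranone driven by aromatisation. The ring C1–C6 (ring A'' of unit 2) closes in the 6-(enolendo)-exo-trig mode; no stereocentre is formed, and because the new ring is symmetric the C8–C8'' bond is not yet a stereogenic axis. The selectivity needed is acylation at carbon over acylation at oxygen, and it is secured by the C3 benzyl enol ether, which removes the C2 acidity that would deactivate the ester and makes the O-cyclised product (16 itself) a neutral lactone that alkoxide reopens, leaving the phenoxide as the only irreversible exit. Using benzyloxide as the sole alkoxide makes ester exchange and addition–elimination at chain C3 and at flavone C5 and C7 degenerate. The closest known reaction types are alkoxide opening of 4-alkoxy-6-alkylpyran-2-ones to 3-alkoxy-5-oxohex-2-enoates, Claisen cyclisation of 3,5,7-trioxo esters to acylphloroglucinols, and KOtBu cyclisation of 5-oxo-6-arylhexanoates, including 2,6-disubstituted aryl groups, to 2-arylcyclohexane-1,3-diones.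

Step 10
Reactants: 19 4'-(benzyloxy)acetophenone; 20 diethyl carbonate
Product: 21 ethyl 3-[4-(benzyloxy)phenyl]-3-oxopropanoate
Conditions: NaH, (EtO)2CO, toluene, reflux; AcOH
Reagents that add atoms: diethyl carbonate CCOC(=O)OCC
Why: Crossed Claisen condensation (carbethoxylation of a methyl ketone enolate), driven by deprotonation of the β-keto ester product.

Step 11
Reactants: 18 5,7-bis(benzyloxy)-8-[4-(benzyloxy)-2,6-dihydroxyphenyl]-2-(4-methoxyphenyl)chromen-4-one; 21 ethyl 3-[4-(benzyloxy)phenyl]-3-oxopropanoate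
Product: 22 5,7-bis(benzyloxy)-8-{5-(benzyloxy)-2-[4-(benzyloxy)phenyl]-7-hydroxy-4-oxochromen-8-yl}-2-(4-methoxyphenyl)chromen-4-one (racemic axis)
Conditions: 21 (1.5 equiv), Ph2O, 240–250 °C, N2 sweep
Reagents that add atoms: ethyl 3-[4-(benzyloxy)phenyl]-3-oxopropanoate CCOC(=O)CC(=O)c1ccc(OCc2ccccc2)cc1
Why: Mentzer pyrone synthesis, in which the keto ester loses ethanol to an aroylketene that acylates the very electron-rich free ring carbon (future C4a'') and the adjacent flanking hydroxyl condenses with the aryl ketone; the etherified para oxygen cannot become O1'', which fixes the 8''-linkage, and the two halves of the resorcinol ring are equivalent, so one constitution results.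

Step 12
Reactants: 22 5,7-bis(benzyloxy)-8-{5-(benzyloxy)-2-[4-(benzyloxy)phenyl]-7-hydroxy-4-oxochromen-8-yl}-2-(4-methoxyphenyl)chromen-4-one
Product: 23 5,7-dihydroxy-8-[5,7-dihydroxy-2-(4-hydroxyphenyl)-4-oxochromen-8-yl]-2-(4-methoxyphenyl)chromen-4-one (target, racemic axis)
Conditions: H2 (1 atm), Pd/C, THF/MeOH, rt
Reagents that add atoms: none
Why: Catalytic hydrogenolysis of four aryl benzyl ethers under neutral conditions, which leaves the flavone C2=C3 bonds and the aryl methyl ether untouched and avoids the acid-induced Wessely–Moser isomerisation of 8-linked to 6-linked flavones.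

Compound list
1 | acacetin | COc1ccc(cc1)-c1cc(=O)c2c(O)cc(O)cc2o1 | starting material
2 | allyl bromide | C=CCBr | starting material
3 | benzyl bromide | BrCc1ccccc1 | starting material
4 | 7-(allyloxy)-5-hydroxy-2-(4-methoxyphenyl)chromen-4-one | COc1ccc(cc1)-c1cc(=O)c2c(O)cc(OCC=C)cc2o1 | intermediate (not isolated)
5 | 7-(allyloxy)-5-(benzyloxy)-2-(4-methoxyphenyl)chromen-4-one | COc1ccc(cc1)-c1cc(=O)c2c(OCc3ccccc3)cc(OCC=C)cc2o1 | intermediate
6 | 8-allyl-5-(benzyloxy)-7-hydroxy-2-(4-methoxyphenyl)chromen-4-one | C=CCc1c(O)cc(OCc2ccccc2)c2c(=O)cc(-c3ccc(OC)cc3)oc12 | intermediate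
7 | 8-allyl-5,7-bis(benzyloxy)-2-(4-methoxyphenyl)chromen-4-one | C=CCc1c(OCc2ccccc2)cc(OCc2ccccc2)c2c(=O)cc(-c3ccc(OC)cc3)oc12 | intermediate
8 | [5,7-bis(benzyloxy)-2-(4-methoxyphenyl)-4-oxochromen-8-yl]acetaldehyde | O=CCc1c(OCc2ccccc2)cc(OCc2ccccc2)c2c(=O)cc(-c3ccc(OC)cc3)oc12 | intermediate
9 | [5,7-bis(benzyloxy)-2-(4-methoxyphenyl)-4-oxochromen-8-yl]acetic acid | OC(=O)Cc1c(OCc2ccccc2)cc(OCc2ccccc2)c2c(=O)cc(-c3ccc(OC)cc3)oc12 | intermediate
10 | methyl acetoacetate | COC(=O)CC(C)=O | starting material
11 | 1-{[5,7-bis(benzyloxy)-2-(4-methoxyphenyl)-4-oxochromen-8-yl]acetyl}imidazole | O=C(Cc1c(OCc2ccccc2)cc(OCc2ccccc2)c2c(=O)cc(-c3ccc(OC)cc3)oc12)n1ccnc1 | intermediate (not isolated)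
12 | dilithium dianion of methyl acetoacetate | [Li+].[Li+].C=C([O-])C=C([O-])OC | intermediate (not isolated)
13 | methyl 6-[5,7-bis(benzyloxy)-2-(4-methoxyphenyl)-4-oxochromen-8-yl]-3,5-dioxohexanoate | COC(=O)CC(=O)CC(=O)Cc1c(OCc2ccccc2)cc(OCc2ccccc2)c2c(=O)cc(-c3ccc(OC)cc3)oc12 | intermediate
14 | 5,7-bis(benzyloxy)-8-[(4-hydroxy-2-oxopyran-6-yl)methyl]-2-(4-methoxyphenyl)chromen-4-one | O=c1cc(O)cc(Cc2c(OCc3ccccc3)cc(OCc3ccccc3)c3c(=O)cc(-c4ccc(OC)cc4)oc23)o1 | intermediate
15 | benzyl alcohol | OCc1ccccc1 | starting material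
16 | 5,7-bis(benzyloxy)-8-{[4-(benzyloxy)-2-oxopyran-6-yl]methyl}-2-(4-methoxyphenyl)chromen-4-one | O=c1cc(OCc2ccccc2)cc(Cc2c(OCc3ccccc3)cc(OCc3ccccc3)c3c(=O)cc(-c4ccc(OC)cc4)oc23)o1 | intermediate
17 | benzyl (2E)-3-(benzyloxy)-6-[5,7-bis(benzyloxy)-2-(4-methoxyphenyl)-4-oxochromen-8-yl]-5-oxohex-2-enoate (C3 benzyl enol ether of the 3,5-dioxohexanoate; present as its enolate) | O=C(OCc1ccccc1)/C=C(/OCc1ccccc1)CC(=O)Cc1c(OCc2ccccc2)cc(OCc2ccccc2)c2c(=O)cc(-c3ccc(OC)cc3)oc12 | intermediate (not isolated)
18 | 5,7-bis(benzyloxy)-8-[4-(benzyloxy)-2,6-dihydroxyphenyl]-2-(4-methoxyphenyl)chromen-4-one | Oc1cc(OCc2ccccc2)cc(O)c1-c1c(OCc2ccccc2)cc(OCc2ccccc2)c2c(=O)cc(-c3ccc(OC)cc3)oc12 | intermediate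
19 | 4'-(benzyloxy)acetophenone | CC(=O)c1ccc(OCc2ccccc2)cc1 | starting material
20 | diethyl carbonate | CCOC(=O)OCC | starting material
21 | ethyl 3-[4-(benzyloxy)phenyl]-3-oxopropanoate | CCOC(=O)CC(=O)c1ccc(OCc2ccccc2)cc1 | intermediate
22 | 5,7-bis(benzyloxy)-8-{5-(benzyloxy)-2-[4-(benzyloxy)phenyl]-7-hydroxy-4-oxochromen-8-yl}-2-(4-methoxyphenyl)chromen-4-one | COc1ccc(-c2cc(=O)c3c(OCc4ccccc4)cc(OCc4ccccc4)c(-c4c(O)cc(OCc5ccccc5)c5c(=O)cc(-c6ccc(OCc7ccccc7)cc6)oc45)c3o2)cc1 | intermediate
23 | 5,7-dihydroxy-8-[5,7-dihydroxy-2-(4-hydroxyphenyl)-4-oxochromen-8-yl]-2-(4-methoxyphenyl)chromen-4-one | COc1ccc(-c2cc(=O)c3c(O)cc(O)c(-c4c(O)cc(O)c5c(=O)cc(-c6ccc(O)cc6)oc45)c3o2)cc1 | target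

Total step count: 12. Longest linear sequence: 11 (steps 1–9, 11, 12); step 10 is a one-step branch.

Steps most likely to fail

1. **Step 9.**
   - What may go wrong: closure through oxygen may keep returning the pyranone while the open chain is slowly consumed. The losses would come from retro-Claisen cleavage between C4 and C5 or from intermolecular condensation, so that C6–C1 bond formation never competes.
   - Fallback: it sets out from 1 and 3, makes the biaryl bond by known cross-coupling, and comes back at 23.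
   - Exhaustive benzylation of 1 with 3 (K2CO3, DMF, 80 °C) gives 5,7-di-O-benzylacacetin F1. Iodination (I2, AgO2CCF3, CH2Cl2) goes to C8, as is usual for 5,7-dialkoxyflavones, and gives the 8-iodide F2.
   - Commercial apigenin is treated in the same way to give tri-O-benzylapigenin F3 and its 8-iodide F4. Borylation (HBpin, PdCl2(MeCN)2, SPhos, Et3N, dioxane) then gives the 8-pinacolboronate F5.
   - Suzuki–Miyaura coupling of F2 with F5 (Pd(OAc)2, SPhos, K3PO4, toluene/H2O, 100 °C) gives the penta-O-benzyl biflavone F6. Hydrogenolysis under the conditions of step 12 delivers 23.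

2. **Step 11.**
   - What may go wrong: at the required temperature benzyl groups may migrate or be lost. Acylation may stop at oxygen without the shift to carbon, or a second annulation may start at C6''.
   - Fallback: it sets out from 18 and comes back at 22 without high temperature.
   - One equivalent of N-iodosuccinimide (MeCN, −20 °C) iodinates the strongly activated resorcinol ring to give the o-iodophenol F7.
   - Carbonylative annulation of F7 with commercial 1-(benzyloxy)-4-ethynylbenzene (PdCl2(PPh3)2, CO 1 atm, Et2NH, 60–80 °C) forms the ynone. The ynone closes 6-endo through the neighbouring flanking hydroxyl to give 22.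

3. **Step 6.**
   - What may go wrong: proton transfer from the acidic CH2 of the imidazolide to the dianion, or attack of excess dianion at flavone C2, may erode the acylation.
   - Fallback: it sets out from 9 and 10, runs without base, and comes back at 13.
   - Compound 9 with (COCl)2 and catalytic DMF in CH2Cl2 gives the acid chloride F8.
   - Compound 10 with Me3SiCl/Et3N gives methyl 3-(trimethylsilyloxy)but-2-enoate F9. LiN(iPr)2 followed by Me3SiCl then gives 1-methoxy-1,3-bis(trimethylsilyloxy)buta-1,3-diene F10.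
   - F8 and F10 are combined in CH2Cl2 from −78 to 20 °C (γ-acylation of a bis-silyl dienol ether). Aqueous work-up gives 13.

Further compounds
F1 | step 9 | 5,7-bis(benzyloxy)-2-(4-methoxyphenyl)chromen-4-one | COc1ccc(cc1)-c1cc(=O)c2c(OCc3ccccc3)cc(OCc3ccccc3)cc2o1
F2 | step 9 | 5,7-bis(benzyloxy)-8-iodo-2-(4-methoxyphenyl)chromen-4-one | COc1ccc(cc1)-c1cc(=O)c2c(OCc3ccccc3)cc(OCc3ccccc3)c(I)c2o1
F3 | step 9 | 5,7-bis(benzyloxy)-2-[4-(benzyloxy)phenyl]chromen-4-one | O=c1cc(-c2ccc(OCc3ccccc3)cc2)oc2cc(OCc3ccccc3)cc(OCc3ccccc3)c12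
F4 | step 9 | 5,7-bis(benzyloxy)-2-[4-(benzyloxy)phenyl]-8-iodochromen-4-one | O=c1cc(-c2ccc(OCc3ccccc3)cc2)oc2c(I)c(OCc3ccccc3)cc(OCc3ccccc3)c12
F5 | step 9 | 5,7-bis(benzyloxy)-2-[4-(benzyloxy)phenyl]-8-(4,4,5,5-tetramethyl-1,3,2-dioxaborolan-2-yl)chromen-4-one | O=c1cc(-c2ccc(OCc3ccccc3)cc2)oc2c(B3OC(C)(C)C(C)(C)O3)c(OCc3ccccc3)cc(OCc3ccccc3)c12
F6 | step 9 | 5,7-bis(benzyloxy)-8-{5,7-bis(benzyloxy)-2-[4-(benzyloxy)phenyl]-4-oxochromen-8-yl}-2-(4-methoxyphenyl)chromen-4-one | COc1ccc(-c2cc(=O)c3c(OCc4ccccc4)cc(OCc4ccccc4)c(-c4c(OCc5ccccc5)cc(OCc5ccccc5)c5c(=O)cc(-c6ccc(OCc7ccccc7)cc6)oc45)c3o2)cc1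
F7 | step 11 | 5,7-bis(benzyloxy)-8-[4-(benzyloxy)-2,6-dihydroxy-3-iodophenyl]-2-(4-methoxyphenyl)chromen-4-one | Oc1cc(OCc2ccccc2)c(I)c(O)c1-c1c(OCc2ccccc2)cc(OCc2ccccc2)c2c(=O)cc(-c3ccc(OC)cc3)oc12
F8 | step 6 | [5,7-bis(benzyloxy)-2-(4-methoxyphenyl)-4-oxochromen-8-yl]acetyl chloride | ClC(=O)Cc1c(OCc2ccccc2)cc(OCc2ccccc2)c2c(=O)cc(-c3ccc(OC)cc3)oc12
F9 | step 6 | methyl 3-(trimethylsilyloxy)but-2-enoate | COC(=O)C=C(C)O[Si](C)(C)C
F10 | step 6 | 1-methoxy-1,3-bis(trimethylsilyloxy)buta-1,3-diene | COC(=CC(=C)O[Si](C)(C)C)O[Si](C)(C)C
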